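## The problem

The target is a 2-arylbenzofuran. Furan carbon C2 carries ring B (2-hydroxy-4-methoxyphenyl), C3 carries a methoxy group, and ring A (C3a, C4 to C7, C7a) carries a prenyl group on C5 and a free hydroxyl on C6. There is no stereocentre, so nothing has to be controlled in three dimensions; the difficulty is regiochemical. Four oxygen substituents must be told apart (two methylated, two free), and the prenyl group must sit on C5 and not on C7 or on oxygen. Joining the rings by substitution on a preformed resorcinol-type ring A meets this head-on, because C-prenylation of such rings gives C5, C7 and O-alkylated mixtures. The fragile parts are the ortho-prenylphenol, which closes to a 2,2-dimethylchroman under acid and rules out hydrogenolysis, and the 3-methoxybenzofuran, an enol ether that tolerates neither acid nor oxidants. The enabling feature is that the edge C5(prenyl)–C6(OH)–C7 is, atom for atom, the enol form of 6-methylhept-5-en-2-one (C5 is its C3, C6 its carbonyl carbon, C7 its methyl group). The remaining ring A atoms C4, C3a and C7a, together with O1, C2 and C3, form a furan-3-carbaldehyde (C4 is the formyl carbon) with a leaving group on the adjacent ring carbon C7a. These two pieces are already at the oxidation level of the phenol, so ring A can be assembled around a prenyl group that was attached earlier to an sp3 carbon, where its position is not in doubt.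

## Retrosynthesis

**17 to 16.** The target 17 is traced back to its ring B triisopropylsilyl ether 16 by cutting one O–Si bond. A silyl ether is preferred to an acetal or benzyl ether because fluoride is the only deprotection that leaves both the ortho-prenylphenol and the enol ether alone. The ring B phenol cannot stay free earlier, since it would quench the organolithium, the ketene ylide and the chloroiminium reagent used before. The ring A phenol needs no protection because it is only created one step before the end.

**16 to 11 and 14.** Ring A of 16 is opened at C4=C5 and C7–C7a, giving the chloroformylfuran 11 and the α-prenyl β-ketophosphonate 14; the dienone 15 lies between them in the forward direction. Neighbouring cuts are weaker: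
- Removing the prenyl group from C5 brings back the C5/C7/O selectivity problem.
- Cutting the furan ring instead (O1–C2, C2–C3) leaves a prenylated resorcinol that must again be made by arene substitution.
- Cutting the same two bonds with the plain ketone in place of 14 would let the methyl carbon condense with the aldehyde and put prenyl on C7.

The gain is large: ring A disappears, 11 already holds all four furan substituents in their final form, and 14 is one alkylation from a catalogue compound. The forward reaction must achieve three things:
- olefination by a hindered, α-branched phosphonate;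
- the geometry of C4=C5 with acetyl cis to the furan;
- closure through carbon with loss of chloride.

No oxidant is needed.

**14 to 12 and 13.** The bond between the phosphorus-bearing carbon and the prenyl CH2 is cut, giving dimethyl (2-oxopropyl)phosphonate 12 and prenyl bromide 13. Acylating a homoprenylphosphonate would reach 14 as well but takes two steps. The forward reaction must stop at mono-C-alkylation.

**11 to 9.** The formyl C–C bond at furan C3 and the C–Cl bond at furan C2 are both traced to the butenolide 9, whose lactone carbonyl becomes the chloride; the iminium salt 10 is the intermediate. One haloformylation installs both groups and aromatises the ring, whereas a metalation route would need a separate chlorination and a separate formylation. The precursor is simpler by one ring oxidation level and two substituents. The reaction must choose lactone C3 over ring B, and the silyl ether must survive.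

**9 to 6 and 7.** The lactone O–C(=O) bond and the C3=C4 double bond of 9 are cut, giving the mandelate 6 and the ketene ylide 7, which supplies two ring carbons; the ester ylide 8 is the intermediate. The classical neighbour (acetate, Dieckmann closure to the tetronic acid, O-methylation) costs three steps and raises an O-methylation regiochemistry question. Here the methoxy group of the ester becomes the enol ether directly. The reaction needs a hindered secondary alcohol to add to the ylide and an ester-stabilised ylide to olefinate an ester.

**6 to 1.** The mandelate 6 comes from the α-keto ester 5 by reduction. The aryl–C(O) bond of 5 is cut to the aryl bromide 2 (through aryllithium 4) and dimethyl oxalate 3, and 2 comes from 2-bromo-5-methoxyphenol 1 by silylation. The bromine of 1 fixes the attachment point ortho to OH and para to OMe, which Friedel–Crafts acylation of the parent phenol would not do cleanly. The forward steps require low temperature (no silyl migration, no double addition) and a chemoselective ketone reduction.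

## Roads not taken

**Alternative 1:** The cut runs through O1–C2 and C2–C3. C2 would arrive as the benzylic carbon of the ring B sulfonium salt [4-methoxy-2-(methoxymethoxy)benzyl]diphenylsulfonium tetrafluoroborate A3. Ring A with C3 would arrive as a masked salicylate, 7-(methoxymethoxy)-2,2-dimethyl-6-(3-methylbut-2-enyl)-4H-1,3-benzodioxin-4-one A2. In the forward step the ylide from A3 and a silylamide base attacks the carbonyl of A2, the ketal collapses, and the freed phenoxide displaces the sulfide at the same carbon. This closes the five-membered ring to the racemic coumaranone 6-(methoxymethoxy)-2-[4-methoxy-2-(methoxymethoxy)phenyl]-5-(3-methylbut-2-enyl)benzofuran-3(2H)-one A1.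
- Merits: the plan is convergent, both partners are ordinary aromatic compounds, and each bond-forming event is a polar process of a known kind (acyl transfer to a sulfur ylide, alkylation by an α-keto sulfonium). In this respect its key step is more secure than the one chosen.
- Weak points: A1 is not yet a benzofuran. Its enol oxygen must be methylated in competition with C-alkylation at C2, and two acetals must then be removed with acid, the one reagent class the ortho-prenylphenol and the enol ether tolerate poorly. A2 also already contains the prenylated ring A, so the C5/C7 problem is moved into its preparation, not solved.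
- Comparison: the chosen plan offers a less certain key step, but it delivers 16 with the methyl ethers and the prenyl position already correct and only a fluoride step to follow.

**Alternative 2:** Only C2=C3 is cut. The precursor is the phosphonium salt {[2-{[4-methoxy-2-(triisopropylsilyloxy)benzoyl]oxy}-5-(3-methylbut-2-enyl)-4-(triisopropylsilyloxy)phenyl](methoxy)methyl}triphenylphosphonium bromide A5. Its ylide attacks the neighbouring aryl ester and expels the phosphine oxide, giving the target's bis(triisopropylsilyl) ether A4.
- Merits: intramolecular ester olefination of ortho-acyloxybenzyl ylides is an established route to 2-arylbenzofurans. The 3-methoxy group is in place as soon as the ring closes, and a single fluoride step follows. On post-key-step economy it equals the chosen plan, and its bond construction is nearer to precedent.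
- Weak points: the ylide carbon bears a methoxy group, which makes the ylide unstabilised and the salt itself an O,P-acetal. Preparing A5 requires acid-mediated substitution next to an aryl ester and two silyl ethers. Ring A must be bought or made as a benzaldehyde with three differentiated oxygen functions and a prenyl group already on C5, so the sequence is several steps longer and again depends on regioselective arene prenylation.
- Comparison: the chosen plan accepts an unprecedented ring closure in exchange for a shorter route in which the prenyl position is decided by alkylating 12.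

**Alternative 3:** The cut runs through C3a–C7a and C6–C7. Ring A is made from a furan and an alkyne, from the racemic 2-acylfuran 2-(ethynyloxy)-2-[4-methoxy-2-(triisopropylsilyloxy)phenyl]-1-[4-(3-methylbut-2-enyl)furan-2-yl]ethan-1-one A7. On heating, the furan would add the tethered ynol ether across its 2,5-positions. The oxygen bridge would then open to the phenol, giving racemic 6-hydroxy-2-[4-methoxy-2-(triisopropylsilyloxy)phenyl]-5-(3-methylbut-2-enyl)benzofuran-3(2H)-one A6.
- Merits: like the chosen plan it builds ring A de novo, so the prenyl position is set by the furan substitution. It needs no base and no leaving group, and the phenol oxygen comes from the furan.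
- Weak points:
  - A7 is an ynol ether of an α-hydroxy ketone whose α-hydrogen is activated twice, and the usual strongly basic ynol ether syntheses do not fit it.
  - A 2-acylfuran is an electron-poor diene.
  - The bridge must open at the C3a–O bond, although the ring oxygen on C7a stabilises the cation from C6–O cleavage better.
  - A6 has a free ring A phenol beside the ketone, so methylating the enol oxygen selectively would need extra protecting-group steps.
- Comparison: the idea is the closest in spirit to the chosen plan, but the chosen plan reaches the correctly methylated benzofuran directly from precursors available in at most five steps.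

Key step: step 7

Remark: the target has no stereocentre, so 6, 8, 9 and 14 are carried as racemates; their stereocentres become sp2 carbons in steps 5 and 7. Compound 7 is treated as a purchased starting material because it supplies C3a and C7a.

## Route

Step 1
Reactants: 1 2-bromo-5-methoxyphenol
Product: 2 (2-bromo-5-methoxyphenoxy)tri(propan-2-yl)silane
Conditions: i-Pr3SiCl, imidazole, DMF, rt
Reagents that add atoms: chlorotri(propan-2-yl)silane, CC(C)[Si](Cl)(C(C)C)C(C)C
Why: Standard imidazole-mediated silylation of a phenol; the triisopropylsilyl ether is chosen because it resists the organolithium, ylide and chloroiminium reagents that follow and is removed by fluoride at the end.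

Step 2
Reactants: 2 (2-bromo-5-methoxyphenoxy)tri(propan-2-yl)silane; 3 dimethyl oxalate
Product: 5 methyl 2-[4-methoxy-2-(triisopropylsilyloxy)phenyl]-2-oxoacetate, via aryllithium 4 (not isolated)
Conditions: n-BuLi, THF, −78 °C; cannulated into 3 (3 equiv), THF, −78 °C; aq. NH4Cl
Reagents that add atoms: none
Why: Bromine–lithium exchange followed by inverse addition to excess dialkyl oxalate is the standard acylation route to aryl glyoxylates; at −78 °C the tetrahedral adduct persists until the quench, so a second addition is avoided, and the bulky silyl group should not migrate from oxygen to carbon.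

Step 3
Reactants: 5 methyl 2-[4-methoxy-2-(triisopropylsilyloxy)phenyl]-2-oxoacetate
Product: 6 methyl 2-hydroxy-2-[4-methoxy-2-(triisopropylsilyloxy)phenyl]acetate (racemic)
Conditions: NaBH4 (0.5 equiv), MeOH–THF, −20 °C
Reagents that add atoms: none
Why: Chemoselective borohydride reduction of the ketone of an α-keto ester at low temperature; the new stereocentre is formed as a racemate and is erased in step 5.

Step 4
Reactants: 6 methyl 2-hydroxy-2-[4-methoxy-2-(triisopropylsilyloxy)phenyl]acetate; 7 (triphenyl-λ5-phosphanylidene)ethenone (Ph3P=C=C=O)
Product: 9 4-methoxy-5-[4-methoxy-2-(triisopropylsilyloxy)phenyl]furan-2(5H)-one (racemic), via ester ylide 8 (not isolated)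
Conditions: PhCO2H (cat.), toluene, 110 °C
Reagents that add atoms: none
Why: Domino addition–intramolecular Wittig olefination of an α-hydroxy ester with the ketene ylide: the alcohol adds to the cumulated ylide to give ester ylide 8, which olefinates the neighbouring methyl ester, so the ester methoxy group becomes the 4-methoxy group of the tetronate with no separate O-methylation.

Step 5
Reactants: 9 4-methoxy-5-[4-methoxy-2-(triisopropylsilyloxy)phenyl]furan-2(5H)-one
Product: 11 2-chloro-4-methoxy-5-[4-methoxy-2-(triisopropylsilyloxy)phenyl]furan-3-carbaldehyde, via iminium chloride 10 (not isolated)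
Conditions: POCl3 (3 equiv), DMF, 0 to 60 °C; aq. NaOAc
Reagents that add atoms: N,N-dimethylformamide, CN(C)C=O; phosphoryl chloride, O=P(Cl)(Cl)Cl; water, O
Why: Vilsmeier–Haack–Arnold haloformylation of an enolisable five-membered lactone, as practised on benzofuran-2(3H)-one and on 4-methoxy-3-pyrrolin-2-one: the lactone reacts through its 2-hydroxyfuran tautomer, the only free ring carbon C3 is formylated and the activated carbonyl oxygen is exchanged for chloride. C5 is blocked by the aryl group, and ring B, with its bulky and weakly donating silyloxy group, should be the slower nucleophile.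

Step 6
Reactants: 12 dimethyl (2-oxopropyl)phosphonate; 13 1-bromo-3-methylbut-2-ene
Product: 14 dimethyl (6-methyl-2-oxohept-5-en-3-yl)phosphonate (racemic)
Conditions: 12 (1.2 equiv), NaH, THF, 0 °C; 13, 0 °C to rt
Reagents that add atoms: none
Why: C-alkylation of the sodium enolate of a β-ketophosphonate at the carbon between phosphorus and carbonyl by a reactive allylic bromide; a slight excess of 12 holds back dialkylation.

Step 7
Reactants: 11 2-chloro-4-methoxy-5-[4-methoxy-2-(triisopropylsilyloxy)phenyl]furan-3-carbaldehyde; 14 dimethyl (6-methyl-2-oxohept-5-en-3-yl)phosphonate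
Product: 16 3-methoxy-2-[4-methoxy-2-(triisopropylsilyloxy)phenyl]-5-(3-methylbut-2-enyl)benzofuran-6-ol, via dienone 15 (not isolated)
Conditions: 14 (1.2 equiv), NaH, THF, 0 °C; 11, 0 °C to rt; then Cs2CO3 (3 equiv), PhSH (0.2 equiv), DMF, 80 °C
Reagents that add atoms: none
Why: Proposed new method: the sodium salt of 14 adds to the aldehyde of 11 and loses dimethyl phosphate (Horner–Wadsworth–Emmons olefination), which forms C4=C5 and fixes prenyl on C5 because only the phosphorus-bearing carbon can olefinate; the closest known reaction type is the base-mediated [3+3] benzannulation of β-chlorovinyl aldehydes from Vilsmeier haloformylation with 1,3-dinucleophiles such as acetonedicarboxylates, and a ketophosphonate as the C3 partner on a chlorofuran has no precedent. Carbonate then enolises the methyl ketone of 15 reversibly, and in the isomer with acetyl cis to the furan the 2-oxidohexatriene C7=C6–C5=C4–C3a=C7a closes ring A by thermal disrotatory six-electron electrocyclisation, in polar terms a 6-endo attack of the enolate carbon on the chlorine-bearing furan carbon, forming C7–C7a. Vinylogous loss of chloride from C7a and tautomerisation of the cyclohexadienone give the ring A phenoxide, so the aromatic oxidation level is reached without an oxidant. No stereocentre is created, since the sp3 carbon C7a of the cyclised intermediate becomes planar again. The selectivity the step needs is the geometry of C4=C5: the olefination is expected to favour the unproductive isomer with acetyl trans to the furan, so catalytic benzenethiolate is added to interconvert the isomers by reversible conjugate addition at C4 while the productive isomer is drained irreversibly. This equilibration is preferred to deprotonation at the doubly allylic CH2 of the prenyl group, which could move the prenyl double bond into conjugation. Closure through carbon is expected to prevail over closure through the enolate oxygen because the O-closed 2H-pyran can reopen, whereas the C-closed ring ends as a benzene.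

Step 8
Reactants: 16 3-methoxy-2-[4-methoxy-2-(triisopropylsilyloxy)phenyl]-5-(3-methylbut-2-enyl)benzofuran-6-ol
Product: 17 2-(2-hydroxy-4-methoxyphenyl)-3-methoxy-5-(3-methylbut-2-enyl)benzofuran-6-ol
Conditions: Bu4NF, AcOH, THF, 0 °C
Reagents that add atoms: none
Why: Fluoride cleavage of an aryl silyl ether; acetic acid buffering keeps both phenols protonated, and neither the prenyl group nor the enol ether reacts with fluoride.

## Compound list

1 | 2-bromo-5-methoxyphenol | COc1ccc(Br)c(O)c1 | starting material
2 | (2-bromo-5-methoxyphenoxy)tri(propan-2-yl)silane | COc1ccc(Br)c(O[Si](C(C)C)(C(C)C)C(C)C)c1 | intermediate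
3 | dimethyl oxalate | COC(=O)C(=O)OC | starting material
4 | [4-methoxy-2-(triisopropylsilyloxy)phenyl]lithium (not isolated) | [Li]c1ccc(OC)cc1O[Si](C(C)C)(C(C)C)C(C)C | intermediate
5 | methyl 2-[4-methoxy-2-(triisopropylsilyloxy)phenyl]-2-oxoacetate | COC(=O)C(=O)c1ccc(OC)cc1O[Si](C(C)C)(C(C)C)C(C)C | intermediate
6 | methyl 2-hydroxy-2-[4-methoxy-2-(triisopropylsilyloxy)phenyl]acetate (racemic) | COC(=O)C(O)c1ccc(OC)cc1O[Si](C(C)C)(C(C)C)C(C)C | intermediate
7 | (triphenyl-λ5-phosphanylidene)ethenone, Ph3P=C=C=O | O=C=C=P(c1ccccc1)(c1ccccc1)c1ccccc1 | starting material
8 | methyl 2-[4-methoxy-2-(triisopropylsilyloxy)phenyl]-2-{[(triphenyl-λ5-phosphanylidene)acetyl]oxy}acetate (racemic, not isolated) | COC(=O)C(OC(=O)C=P(c1ccccc1)(c1ccccc1)c1ccccc1)c1ccc(OC)cc1O[Si](C(C)C)(C(C)C)C(C)C | intermediate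
9 | 4-methoxy-5-[4-methoxy-2-(triisopropylsilyloxy)phenyl]furan-2(5H)-one (racemic) | COC1=CC(=O)OC1c1ccc(OC)cc1O[Si](C(C)C)(C(C)C)C(C)C | intermediate
10 | N-({2-chloro-4-methoxy-5-[4-methoxy-2-(triisopropylsilyloxy)phenyl]furan-3-yl}methylidene)-N-methylmethanaminium chloride (not isolated) | C[N+](C)=Cc1c(Cl)oc(-c2ccc(OC)cc2O[Si](C(C)C)(C(C)C)C(C)C)c1OC.[Cl-] | intermediate
11 | 2-chloro-4-methoxy-5-[4-methoxy-2-(triisopropylsilyloxy)phenyl]furan-3-carbaldehyde | O=Cc1c(Cl)oc(-c2ccc(OC)cc2O[Si](C(C)C)(C(C)C)C(C)C)c1OC | intermediate
12 | dimethyl (2-oxopropyl)phosphonate | CC(=O)CP(=O)(OC)OC | starting material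
13 | 1-bromo-3-methylbut-2-ene | CC(C)=CCBr | starting material
14 | dimethyl (6-methyl-2-oxohept-5-en-3-yl)phosphonate (racemic) | CC(=O)C(CC=C(C)C)P(=O)(OC)OC | intermediate
15 | 3-({2-chloro-4-methoxy-5-[4-methoxy-2-(triisopropylsilyloxy)phenyl]furan-3-yl}methylidene)-6-methylhept-5-en-2-one (E/Z mixture at the new double bond, not isolated) | CC(=O)C(CC=C(C)C)=Cc1c(Cl)oc(-c2ccc(OC)cc2O[Si](C(C)C)(C(C)C)C(C)C)c1OC | intermediate
16 | 3-methoxy-2-[4-methoxy-2-(triisopropylsilyloxy)phenyl]-5-(3-methylbut-2-enyl)benzofuran-6-ol | COc1ccc(-c2oc3cc(O)c(CC=C(C)C)cc3c2OC)c(O[Si](C(C)C)(C(C)C)C(C)C)c1 | intermediate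
17 | 2-(2-hydroxy-4-methoxyphenyl)-3-methoxy-5-(3-methylbut-2-enyl)benzofuran-6-ol | COc1ccc(-c2oc3cc(O)c(CC=C(C)C)cc3c2OC)c(O)c1 | target

## Step count and risk

Total step count: 8. Longest linear sequence: 7 steps (steps 1 to 5, then 7 and 8); step 6 is a one-step side branch.

**Step 7 (key step).** Three things are most likely to go wrong.
- The dienone may stall at the isomer with acetyl trans to the furan, if thiolate addition to the hindered, electron-rich β-carbon equilibrates the isomers more slowly than the material decomposes.
- The electrocyclisation may be slow, because the chlorine-bearing furan carbon is no longer activated once the aldehyde has been consumed.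
- The α-branched phosphonate may olefinate sluggishly, or its carbanion may displace the activated chloride of 11 before it finds the aldehyde.

Partial loss of the silyl ether under carbonate in hot DMF would be harmless, since it only anticipates step 8.

The fallback sets out from 11 and returns at 16. It forms the same two ring A bonds in the opposite order, using known reactions:
- Commercial 6-methylhept-5-en-2-one F1 is converted (LiN(i-Pr)2, Me3SiCl, THF, −78 °C) into its kinetic silyl enol ether trimethyl[(6-methylhepta-1,5-dien-2-yl)oxy]silane F2.
- Aldehyde 11 is masked (HC(OMe)3, MeOH, pyridinium p-toluenesulfonate) as 2-chloro-3-(dimethoxymethyl)-4-methoxy-5-[4-methoxy-2-(triisopropylsilyloxy)phenyl]furan F3.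
- Regiospecific palladium-catalysed α-heteroarylation of the silyl enol ether (Pd2(dba)3, P(t-Bu)3, Bu3SnF, CsF, toluene, 85 °C) joins C7 to C7a and gives 1-{3-(dimethoxymethyl)-4-methoxy-5-[4-methoxy-2-(triisopropylsilyloxy)phenyl]furan-2-yl}-6-methylhept-5-en-2-one F4.
- Mild acetal hydrolysis (pyridinium p-toluenesulfonate, acetone–water) frees 4-methoxy-5-[4-methoxy-2-(triisopropylsilyloxy)phenyl]-2-(6-methyl-2-oxohept-5-enyl)furan-3-carbaldehyde F5.
- Intramolecular aldol condensation (piperidinium acetate, toluene, 60 °C) of the prenyl-bearing α-carbon with the aldehyde forms C4=C5 inside the ring and tautomerises to 16.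

Here the kinetic enol ether, not phosphorus, decides the regiochemistry, and the alkene geometry question disappears because the double bond is born in the ring.

**Step 5.** Three things may go wrong: competing electrophilic formylation of ring B at the position para to the silyloxy group; arrest at the aminomethylene lactone stage without exchange of the lactone oxygen for chloride; and acid-induced loss of the silyl ether. The fallback separates the two events. It sets out from 9 and returns at 11. Aminomethylenation under basic conditions (t-BuOCH(NMe2)2, toluene, 80 °C) gives the push–pull lactone 3-[(dimethylamino)methylidene]-4-methoxy-5-[4-methoxy-2-(triisopropylsilyloxy)phenyl]furan-2(3H)-one F6, and no chloroiminium electrophile is present to attack ring B. POCl3 alone in CH2Cl2 at 0 °C then converts the vinylogous carbamate into the iminium salt 10, which is hydrolysed to 11.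

**Step 4.** The hindered benzylic alcohol may add slowly to the ketene ylide, or the ester-stabilised ylide 8 may fail to olefinate the ester carbonyl, so the reaction could stall at 8 or lose the ylide to adventitious water. The fallback sets out from 6 and returns at 9 by the classical three-step route:
- Acetylation (Ac2O, pyridine, 4-dimethylaminopyridine) gives methyl 2-acetoxy-2-[4-methoxy-2-(triisopropylsilyloxy)phenyl]acetate F7.
- Dieckmann closure (LiN(SiMe3)2, THF, −78 to 0 °C) gives the tetronic acid 4-hydroxy-5-[4-methoxy-2-(triisopropylsilyloxy)phenyl]furan-2(5H)-one F8.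
- O-Methylation at the 4-oxygen (Me2SO4, K2CO3, acetone) gives 9.

**Step 2.** The aryllithium may undergo migration of silicon from oxygen to the lithiated carbon if the temperature rises, and the product may be over-added by a second aryllithium. The fallback avoids the carbanion altogether. It sets out from 2 and returns at 6, bypassing 5:
- Miyaura borylation (bis(pinacolato)diboron, PdCl2(dppf), KOAc, dioxane, 90 °C) gives 2-[4-methoxy-2-(triisopropylsilyloxy)phenyl]-4,4,5,5-tetramethyl-1,3,2-dioxaborolane F9.
- Rhodium-catalysed 1,2-addition of this boronate to methyl glyoxylate ([RhCl(cod)]2, K3PO4, aqueous dioxane, 60 °C) gives the mandelate 6 directly.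

## Further compounds

F1 | step 7 | 6-methylhept-5-en-2-one (purchased) | CC(=O)CCC=C(C)C
F2 | step 7 | trimethyl[(6-methylhepta-1,5-dien-2-yl)oxy]silane | C=C(CCC=C(C)C)O[Si](C)(C)C
F3 | step 7 | 2-chloro-3-(dimethoxymethyl)-4-methoxy-5-[4-methoxy-2-(triisopropylsilyloxy)phenyl]furan | COC(OC)c1c(Cl)oc(-c2ccc(OC)cc2O[Si](C(C)C)(C(C)C)C(C)C)c1OC
F4 | step 7 | 1-{3-(dimethoxymethyl)-4-methoxy-5-[4-methoxy-2-(triisopropylsilyloxy)phenyl]furan-2-yl}-6-methylhept-5-en-2-one | COC(OC)c1c(CC(=O)CCC=C(C)C)oc(-c2ccc(OC)cc2O[Si](C(C)C)(C(C)C)C(C)C)c1OC
F5 | step 7 | 4-methoxy-5-[4-methoxy-2-(triisopropylsilyloxy)phenyl]-2-(6-methyl-2-oxohept-5-enyl)furan-3-carbaldehyde | O=Cc1c(CC(=O)CCC=C(C)C)oc(-c2ccc(OC)cc2O[Si](C(C)C)(C(C)C)C(C)C)c1OC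
F6 | step 5 | 3-[(dimethylamino)methylidene]-4-methoxy-5-[4-methoxy-2-(triisopropylsilyloxy)phenyl]furan-2(3H)-one | CN(C)C=C1C(=O)OC(c2ccc(OC)cc2O[Si](C(C)C)(C(C)C)C(C)C)=C1OC
F7 | step 4 | methyl 2-acetoxy-2-[4-methoxy-2-(triisopropylsilyloxy)phenyl]acetate (racemic) | COC(=O)C(OC(C)=O)c1ccc(OC)cc1O[Si](C(C)C)(C(C)C)C(C)C
F8 | step 4 | 4-hydroxy-5-[4-methoxy-2-(triisopropylsilyloxy)phenyl]furan-2(5H)-one (racemic) | O=C1C=C(O)C(c2ccc(OC)cc2O[Si](C(C)C)(C(C)C)C(C)C)O1
F9 | step 2 | 2-[4-methoxy-2-(triisopropylsilyloxy)phenyl]-4,4,5,5-tetramethyl-1,3,2-dioxaborolane | COc1ccc(B2OC(C)(C)C(C)(C)O2)c(O[Si](C(C)C)(C(C)C)C(C)C)c1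
A1 | alternative 1 | 6-(methoxymethoxy)-2-[4-methoxy-2-(methoxymethoxy)phenyl]-5-(3-methylbut-2-enyl)benzofuran-3(2H)-one (racemic) | O=C1C(c2ccc(OC)cc2OCOC)Oc2cc(OCOC)c(CC=C(C)C)cc21
A2 | alternative 1 | 7-(methoxymethoxy)-2,2-dimethyl-6-(3-methylbut-2-enyl)-4H-1,3-benzodioxin-4-one | CC1(C)OC(=O)c2cc(CC=C(C)C)c(OCOC)cc2O1
A3 | alternative 1 | [4-methoxy-2-(methoxymethoxy)benzyl]diphenylsulfonium tetrafluoroborate | COCOc1cc(OC)ccc1C[S+](c1ccccc1)c1ccccc1.F[B-](F)(F)F
A4 | alternative 2 | bis(triisopropylsilyl) ether of the target | COc1ccc(-c2oc3cc(O[Si](C(C)C)(C(C)C)C(C)C)c(CC=C(C)C)cc3c2OC)c(O[Si](C(C)C)(C(C)C)C(C)C)c1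
A5 | alternative 2 | {[2-{[4-methoxy-2-(triisopropylsilyloxy)benzoyl]oxy}-5-(3-methylbut-2-enyl)-4-(triisopropylsilyloxy)phenyl](methoxy)methyl}triphenylphosphonium bromide (racemic) | COC(c1cc(CC=C(C)C)c(O[Si](C(C)C)(C(C)C)C(C)C)cc1OC(=O)c1ccc(OC)cc1O[Si](C(C)C)(C(C)C)C(C)C)[P+](c1ccccc1)(c1ccccc1)c1ccccc1.[Br-]
A6 | alternative 3 | 6-hydroxy-2-[4-methoxy-2-(triisopropylsilyloxy)phenyl]-5-(3-methylbut-2-enyl)benzofuran-3(2H)-one (racemic) | O=C1C(c2ccc(OC)cc2O[Si](C(C)C)(C(C)C)C(C)C)Oc2cc(O)c(CC=C(C)C)cc21
A7 | alternative 3 | 2-(ethynyloxy)-2-[4-methoxy-2-(triisopropylsilyloxy)phenyl]-1-[4-(3-methylbut-2-enyl)furan-2-yl]ethan-1-one (racemic) | C#COC(C(=O)c1cc(CC=C(C)C)co1)c1ccc(OC)cc1O[Si](C(C)C)(C(C)C)C(C)C
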